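## The problem

Target 20 is a linear trimer of phloroglucinol: three benzene rings, each oxygenated on every second carbon, joined by two diaryl ether bonds (ring A–O–ring B–O–ring C), with one bromine on ring C between two hydroxyl groups. It has no stereocentre, so nothing has to be controlled in that respect; the task is regiochemistry and order of bond formation. Both ether oxygens sit on carbons flanked by two oxygen-bearing carbons (C1 of ring B towards ring A, C1 of ring C towards ring B). Each link therefore has to be made at a crowded, electron-rich position, the worst case for direct arylation of a phenol. The bromine cannot come late, because the unbrominated polyphenol offers seven activated CH positions on three rings. It must be placed on a symmetric ring C precursor and carried through. The aryl bromide then rules out hydrogenolysis, alkyllithium reagents and most zerovalent palladium chemistry in later steps. The electron-rich phenols oxidise to quinones in air and base, so they stay masked as ethers until the last step. The feature that opens the route is ring A: its carbons alternate C–O, C–H, C–O, C–H, C–O, C–H, and one of the three oxygens is the ether to ring B. A cyclobutenone with the aryloxy group on C3 (C=O, CH, C–OAr, CH2) and an alkoxyacetylene (CH, C–OR) give exactly this pattern when merged into a benzene ring.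

## Retrosynthesis

**20 ⇒ 19.** The five O–CH3 bonds and the one O–C2H5 bond are cut. Alkyl ethers are the one protecting group class that survives methoxide, peracid and heating, and they come off without hydrogen or a metal, which benzyl ethers would need at the cost of the C–Br bond. The ethyl group is imposed by the alkyne of the key step, so one reagent has to clear all six ethers. The forward step must leave the two diaryl ether bonds and the bromine in place.

**19 ⇒ 13 + 14.** Ring A is taken apart into a four-carbon and a two-carbon piece. In phenol numbering the cuts are C1–C2 and C3–C4, which tie in the two alkyne carbons, and C1–C6, which is closed in the electrocyclisation. The neighbouring cut would be the ring A–O bond, made by Ullmann coupling of phenol 9 with a 3,5-dialkoxyaryl halide. That pairs a di-ortho-substituted phenol with an electron-rich halide and puts a metal catalyst next to the ring C bromide. In the annulation the ether oxygen is already attached to an sp2 carbon before ring A exists. The precursor 13 lacks ring A and its three oxygens altogether. The forward reaction must open the cyclobutenone thermally and combine the resulting ketene with ethoxyacetylene 14 in one orientation.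

**13 ⇒ 9 + 12, 12 ⇒ 11 ⇒ 10.** The vinylic C–O bond is cut to phenol 9 and the vinylogous acid chloride 12. The chloride goes back to cyclobutane-1,3-dione 11 and from there to the commercial vinylogous ester 10. This is preferred to building the four-membered ring on an aryl ethynyl ether, whose preparation needs an alkyllithium that the bromide would not survive. The forward step asks only that a hindered phenoxide add to an unhindered β-carbon and expel chloride.

**9 ⇒ 7 ⇒ 6 ⇒ 4 + 5.** The phenolic C–O bond of 9 is traced to the formyl group of 7 (aryl migration to oxygen). That formyl group in turn allows ring B to be assembled by substitution: the two C–OCH3 bonds of 7 and the ring B–O–ring C bond of 6 are each cut at a carbon that bore fluorine ortho or para to the aldehyde of 5. Against a copper-mediated coupling for this ether, the substitution needs no metal and runs near room temperature. The forward sequence needs para selectivity in the first substitution.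

**4 ⇒ 2 ⇒ 1.** The same formyl-to-hydroxyl exchange gives the ring C phenol 4 from aldehyde 2. The C–Br bond is cut back to commercial 1, in which C3 and C5 are equivalent. Brominating the aldehyde and not the phenol keeps the oxidation-prone phenol away from the brominating agent.

## Roads not taken

**Alternative 1:** The three hydroxyl groups of ring C are traced to three formyl groups. Tricarbaldehyde A1 would be made by substitution of a halogenated benzenetricarbaldehyde with the phenol carrying rings A and B. It would be oxidised three times with mCPBA (aryl migration to oxygen) and the formates methanolysed to triol A2.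
- Merits: the substitution that joins rings B and C would be easier than any ether formation in the chosen route, because three formyl groups activate the ring. Ring C would emerge with free hydroxyls while rings A and B stay methylated, which tells the rings apart.
- Weak points: in the first oxidation the migrating aryl group still carries two formyl groups and is electron-poor, so hydride migration to the carboxylic acid competes. The phenol with rings A and B still needs a hindered diaryl ether coupling. The bromine would come last, on a free phloroglucinol ring beside a 3,5-dimethoxyphenoxy ring with three activated positions, so monobromination on ring C alone is hard to secure.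
- Comparison: the chosen plan has nothing as easy as that substitution. It offers in return a bromine set in step 1 on a symmetric arene, and aryl migrations only on rings with two ortho methoxy groups.

**Alternative 2:** The cut is at the three C–O bonds of ring B. The forward key step is the one-pot version of steps 3 and 4 of the chosen route: the ring C phenoxide takes the fluorine para to the formyl group, methoxide takes the two ortho fluorines, and the product A3 is the same substance as 7.
- Merits: every reaction is of a well-tried kind, no ring has to be built, and the sequence to the ring B–C phenol is the shortest conceivable. The chosen plan uses the same chemistry for ring B.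
- Weak points: the step does nothing for ring A. After the formyl group has become a hydroxyl, the di-ortho-methoxy phenol still has to be arylated with an electron-rich 3,5-dialkoxyaryl halide under CuI catalysis, which is the hard case of that reaction and puts a metal next to the ring C bromide.
- Comparison: this road is shorter by about three steps and rests entirely on known chemistry, and in both respects it is better. The chosen plan offers in return a metal-free, neutral construction of ring A in which the hindered phenol only adds to an unhindered sp2 carbon. If that fails, its fallback is the endgame of this alternative.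

**Alternative 3:** Two C–C bonds of ring C are cut. The bis-enolate of dimethyl 3-oxopentanedioate A5 would attack both ester groups of aryloxymalonate A4 (rings A and B on the malonate oxygen) and close ring C as the phloroglucinol diester A6 by a double Claisen condensation.
- Merits: the oxygen pattern of ring C is fixed by construction, the partners are cheap, and the two ester groups mark exactly the two positions of which one must end as C–Br and the other as C–H.
- Weak points: the C–H of A4 is the most acidic site in the mixture, and once deprotonated its esters no longer accept an enolate, so the condensation is likely to stall. The two esters must then be told apart (one removed, one exchanged for bromine), which costs several steps on an air-sensitive triol. The phenol with rings A and B again needs a hindered ether coupling.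
- Comparison: both plans build one ring from open-chain parts. This one uses an old condensation type and is better precedented in that respect. The chosen annulation delivers ring A with its final substitution pattern and needs no later adjustment, but it relies on a substrate class not yet tried in that reaction.

Key step: step 8

Remark on the chemistry: 20 is achiral; intermediate 16 forms as a racemate and its stereocentre is lost on ring opening. Ethoxyacetylene 14 is assumed to be used as its commercial solution in hexanes.

## Route

Step 1
Reactants: 1 2,4,6-trimethoxybenzaldehyde
Product: 2 3-bromo-2,4,6-trimethoxybenzaldehyde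
Conditions: NBS (1.0 equiv), MeCN, 0 °C → rt
Reagents that add atoms: N-bromosuccinimide, O=C1CCC(=O)N1Br
Why: Electrophilic aromatic bromination; C3 and C5 are equivalent and each is activated by two ortho and one para methoxy group, and the first bromine together with the formyl group slows a second substitution, so one equivalent should stop at the monobromide.

Step 2
Reactants: 2 3-bromo-2,4,6-trimethoxybenzaldehyde
Product: 4 3-bromo-2,4,6-trimethoxyphenol, via 3-bromo-2,4,6-trimethoxyphenyl formate 3 (not isolated)
Conditions: mCPBA, CH2Cl2, 0 °C → rt; aq. NaHCO3 wash; then K2CO3 (cat.), MeOH, rt, under argon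
Reagents that add atoms: 3-chloroperbenzoic acid (mCPBA), OOC(=O)c1cccc(Cl)c1
Why: Baeyer–Villiger oxidation of the Dakin type; the electron-rich aryl group with two ortho methoxy groups migrates in preference to hydrogen in the Criegee adduct, and the phenol is set free by methanolysis only after the oxidant has been removed.

Step 3
Reactants: 4 3-bromo-2,4,6-trimethoxyphenol; 5 2,4,6-trifluorobenzaldehyde
Product: 6 4-(3-bromo-2,4,6-trimethoxyphenoxy)-2,6-difluorobenzaldehyde
Conditions: K2CO3, DMF, 0 °C → rt
Reagents that add atoms: none
Why: Nucleophilic aromatic substitution through a Meisenheimer adduct stabilised by the formyl group; the di-ortho-substituted phenoxide should take the unhindered fluorine para to the aldehyde in a polar aprotic solvent, where chelation-guided ortho attack is weak, and the new aryloxy group deactivates the ring towards a second phenoxide.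

Step 4
Reactants: 6 4-(3-bromo-2,4,6-trimethoxyphenoxy)-2,6-difluorobenzaldehyde
Product: 7 4-(3-bromo-2,4,6-trimethoxyphenoxy)-2,6-dimethoxybenzaldehyde
Conditions: NaOMe (3 equiv), MeOH/THF, 0 → 50 °C
Reagents that add atoms: sodium methoxide, [Na+].[O-]C
Why: Twofold nucleophilic aromatic substitution of the fluorines ortho to the formyl group; addition is fastest at the C–F carbons, so fluoride should leave well before the para aryloxy group is touched.

Step 5
Reactants: 7 4-(3-bromo-2,4,6-trimethoxyphenoxy)-2,6-dimethoxybenzaldehyde
Product: 9 4-(3-bromo-2,4,6-trimethoxyphenoxy)-2,6-dimethoxyphenol, via aryl formate 8 (not isolated)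
Conditions: mCPBA, CH2Cl2, 0 °C → rt; aq. NaHCO3 wash; then K2CO3 (cat.), MeOH, rt, under argon
Reagents that add atoms: 3-chloroperbenzoic acid (mCPBA), OOC(=O)c1cccc(Cl)c1
Why: Baeyer–Villiger oxidation of the Dakin type; ring B with two ortho methoxy groups and a para aryloxy group migrates readily, and the formate shields the phenol from the peracid until methanolysis.

Step 6
Reactants: 10 3-ethoxycyclobut-2-en-1-one
Product: 11 cyclobutane-1,3-dione
Conditions: 1 M aq. HCl, THF, 0 °C → rt
Reagents that add atoms: water, O
Why: Acid hydrolysis of a vinylogous ester (conjugate addition of water, loss of ethanol) to the known, strongly acidic dione, which is extracted and used at once.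

Step 7
Reactants: 11 cyclobutane-1,3-dione; 9 4-(3-bromo-2,4,6-trimethoxyphenoxy)-2,6-dimethoxyphenol
Product: 13 3-[4-(3-bromo-2,4,6-trimethoxyphenoxy)-2,6-dimethoxyphenoxy]cyclobut-2-en-1-one, via 3-chlorocyclobut-2-en-1-one 12 (not isolated)
Conditions: (COCl)2, DMF (cat.), CH2Cl2, 0 °C; then 9, Et3N, CH2Cl2, 0 °C → rt
Reagents that add atoms: none
Why: Formation of a vinylogous acid chloride from the enol of a cyclic 1,3-dione with the Vilsmeier reagent, then addition–elimination of the phenoxide at C3 of the β-chloroenone; the attack is at an unhindered sp2 carbon, so the two ortho methoxy groups of 9 should be tolerated, and the dione is kept in slight excess over oxalyl chloride so that no acylating agent meets the phenol.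

Step 8
Reactants: 13 3-[4-(3-bromo-2,4,6-trimethoxyphenoxy)-2,6-dimethoxyphenoxy]cyclobut-2-en-1-one; 14 ethoxyacetylene
Product: 19 3-[4-(3-bromo-2,4,6-trimethoxyphenoxy)-2,6-dimethoxyphenoxy]-5-ethoxyphenol, via vinylketene 15 (not isolated), via vinylcyclobutenone 16 (not isolated), via dienylketene 17 (not isolated), via cyclohexadienone 18 (not isolated)
Conditions: 14 (5 equiv), toluene, sealed tube, 80 → 105 °C
Reagents that add atoms: none
Why: Proposed new method: thermal conrotatory 4π opening of 13 should give the aryloxy-substituted vinylketene 15, whose ketene C=C bond adds to ethoxyacetylene in a [2+2] cycloaddition to give vinylcyclobutenone 16; a second 4π opening gives dienylketene 17, and disrotatory 6π electrocyclisation (ketene carbon to the terminal methylene carbon, closing the six-membered carbocycle) followed by tautomerisation of dienone 18 delivers phenol 19. The closest known reaction type is the Danheiser benzannulation of 3-alkyl- and 3-arylcyclobutenones with alkoxyacetylenes to 5-substituted resorcinol monoethers; thermal opening of 3-alkoxycyclobutenones is known from the ring expansion of squarate-derived 4-aryl-4-hydroxycyclobutenones, but a 3-aryloxycyclobutenone has not served as the ketene source in the two-component reaction. The selectivity needed is the orientation of the ketene–alkyne cycloaddition: the electron-rich CH terminus of the ynol ether bonds to the electrophilic ketene carbonyl carbon, the same orientation by which ketene itself and ethoxyacetylene give 10, and this places OH, OEt and OAr on alternate carbons. The opening of 16 is reversible, so the isomer of 17 with the vinyl group turned inward is drained by the irreversible electrocyclisation. No stereocentre remains in the product. The conditions are neutral and metal-free, so the aryl bromide, the methyl ethers and both diaryl ether bonds should pass unchanged; the alkyne is used in excess because it slowly fragments to ketene and ethylene on prolonged heating above about 100 °C.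

Step 9
Reactants: 19 3-[4-(3-bromo-2,4,6-trimethoxyphenoxy)-2,6-dimethoxyphenoxy]-5-ethoxyphenol
Product: 20 4-bromo-2-[4-(3,5-dihydroxyphenoxy)-3,5-dihydroxyphenoxy]benzene-1,3,5-triol
Conditions: BBr3 (excess), CH2Cl2, −78 °C → rt; then H2O, 0 °C
Reagents that add atoms: none
Why: Lewis acid-mediated cleavage of aryl alkyl ethers: each ether oxygen binds boron and bromide attacks the methyl or ethyl carbon in an SN2 step, whereas the diaryl ether bonds and the aryl bromide offer no such carbon and should stay intact.

## Compound list

1 | 2,4,6-trimethoxybenzaldehyde | COc1cc(OC)c(C=O)c(OC)c1 | starting material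
2 | 3-bromo-2,4,6-trimethoxybenzaldehyde | COc1cc(OC)c(Br)c(OC)c1C=O | intermediate
3 | 3-bromo-2,4,6-trimethoxyphenyl formate | COc1cc(OC)c(Br)c(OC)c1OC=O | intermediate
4 | 3-bromo-2,4,6-trimethoxyphenol | COc1cc(OC)c(Br)c(OC)c1O | intermediate
5 | 2,4,6-trifluorobenzaldehyde | O=Cc1c(F)cc(F)cc1F | starting material
6 | 4-(3-bromo-2,4,6-trimethoxyphenoxy)-2,6-difluorobenzaldehyde | O=Cc1c(F)cc(Oc2c(OC)cc(OC)c(Br)c2OC)cc1F | intermediate
7 | 4-(3-bromo-2,4,6-trimethoxyphenoxy)-2,6-dimethoxybenzaldehyde | O=Cc1c(OC)cc(Oc2c(OC)cc(OC)c(Br)c2OC)cc1OC | intermediate
8 | 4-(3-bromo-2,4,6-trimethoxyphenoxy)-2,6-dimethoxyphenyl formate | O=COc1c(OC)cc(Oc2c(OC)cc(OC)c(Br)c2OC)cc1OC | intermediate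
9 | 4-(3-bromo-2,4,6-trimethoxyphenoxy)-2,6-dimethoxyphenol | Oc1c(OC)cc(Oc2c(OC)cc(OC)c(Br)c2OC)cc1OC | intermediate
10 | 3-ethoxycyclobut-2-en-1-one | CCOC1=CC(=O)C1 | starting material
11 | cyclobutane-1,3-dione | O=C1CC(=O)C1 | intermediate
12 | 3-chlorocyclobut-2-en-1-one | O=C1CC(Cl)=C1 | intermediate
13 | 3-[4-(3-bromo-2,4,6-trimethoxyphenoxy)-2,6-dimethoxyphenoxy]cyclobut-2-en-1-one | O=C1CC(Oc2c(OC)cc(Oc3c(OC)cc(OC)c(Br)c3OC)cc2OC)=C1 | intermediate
14 | ethoxyacetylene (ethoxyethyne) | CCOC#C | starting material
15 | 3-[4-(3-bromo-2,4,6-trimethoxyphenoxy)-2,6-dimethoxyphenoxy]buta-1,3-dien-1-one | O=C=CC(=C)Oc1c(OC)cc(Oc2c(OC)cc(OC)c(Br)c2OC)cc1OC | intermediate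
16 | 4-{1-[4-(3-bromo-2,4,6-trimethoxyphenoxy)-2,6-dimethoxyphenoxy]ethenyl}-3-ethoxycyclobut-2-en-1-one (racemic) | CCOC1=CC(=O)C1C(=C)Oc2c(OC)cc(Oc3c(OC)cc(OC)c(Br)c3OC)cc2OC | intermediate
17 | (3E)-5-[4-(3-bromo-2,4,6-trimethoxyphenoxy)-2,6-dimethoxyphenoxy]-3-ethoxyhexa-1,3,5-trien-1-one | O=C=C/C(OCC)=C\C(=C)Oc1c(OC)cc(Oc2c(OC)cc(OC)c(Br)c2OC)cc1OC | intermediate
18 | 5-[4-(3-bromo-2,4,6-trimethoxyphenoxy)-2,6-dimethoxyphenoxy]-3-ethoxycyclohexa-2,4-dien-1-one | CCOC1=CC(=O)CC(Oc2c(OC)cc(Oc3c(OC)cc(OC)c(Br)c3OC)cc2OC)=C1 | intermediate
19 | 3-[4-(3-bromo-2,4,6-trimethoxyphenoxy)-2,6-dimethoxyphenoxy]-5-ethoxyphenol | CCOc1cc(O)cc(Oc2c(OC)cc(Oc3c(OC)cc(OC)c(Br)c3OC)cc2OC)c1 | intermediate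
20 | 4-bromo-2-[4-(3,5-dihydroxyphenoxy)-3,5-dihydroxyphenoxy]benzene-1,3,5-triol | Oc1cc(O)cc(Oc2c(O)cc(Oc3c(O)cc(O)c(Br)c3O)cc2O)c1 | target

## Step count and weak points

Total: 9 steps. Longest linear sequence: 8 steps (steps 1, 2, 3, 4, 5, 7, 8, 9 from 1); step 6 is a one-step side branch.

**Step 8 (key step, new method).**
- What may go wrong: the vinylogous ester resonance of 13 may raise the barrier to ring opening until the temperature needed approaches the range where ethoxyacetylene fragments and polymerises. Phenol 19, once formed, may capture ketene 15 as an aryl ester or exchange with the aryloxy group of 13; a brief methanolysis of the crude product would return the phenol from such an ester.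
- Fallback (known chemistry): it sets out from 9 and comes back to the route at 20. Ullmann-type O-arylation of 9 with 1-iodo-3,5-dimethoxybenzene F1 (CuI, picolinic acid, K3PO4, DMSO, 90 °C) should give 1-[4-(3-bromo-2,4,6-trimethoxyphenoxy)-2,6-dimethoxyphenoxy]-3,5-dimethoxybenzene F2. The aryl iodide should react well before the hindered, electron-rich ring C bromide. BBr3 in CH2Cl2 then cleaves the seven methyl ethers of F2 to 20.

**Step 7.**
- What may go wrong: the strained dione and its chloride may oligomerise or open before the hindered phenoxide has added, and any oxalyl chloride left over would acylate the phenol.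
- Fallback: it sets out from 11 and 9 and comes back at 13. Dione 11 is converted with TsCl and Et3N into the isolable 3-oxocyclobut-1-en-1-yl 4-methylbenzenesulfonate F3, which is purified. It is then treated with the preformed caesium phenoxide of 9 (Cs2CO3, MeCN, rt), so that no chlorinating agent is present during the coupling.

**Step 3.**
- What may go wrong: attack at a fluorine ortho to the formyl group, or a second substitution by phenoxide, would give regioisomers and bis-ethers that are hard to separate. Step 4 adds the risk of slow replacement of the second fluorine.
- Fallback: it sets out from 4 and comes back at 7, bypassing steps 3 and 4. The phenoxide of 4 substitutes the single fluorine of 4-fluoro-2,6-dimethoxybenzaldehyde F4 (Cs2CO3, DMSO, 100 °C), which removes the regiochemical question at the price of a less activated electrophile.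

**Step 9.**
- What may go wrong: dealkylation at six sites may stop short, HBr may promote loss or migration of the bromine once ring C is a free bromophloroglucinol, and the free heptaphenol may oxidise in air during chromatography.
- Fallback: it sets out from 19 and comes back at 20. The crude product of the BBr3 treatment is acetylated at once (Ac2O, pyridine) to 4-bromo-2-[4-(3,5-diacetoxyphenoxy)-3,5-diacetoxyphenoxy]benzene-1,3,5-triyl triacetate F5. This is stable, can be freed from partly alkylated or debrominated material on silica, and is then deacetylated with catalytic NaOMe in degassed MeOH and neutralised with an acidic ion-exchange resin.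

## Further compounds

F1 | step 8 | 1-iodo-3,5-dimethoxybenzene | COc1cc(I)cc(OC)c1
F2 | step 8 | 1-[4-(3-bromo-2,4,6-trimethoxyphenoxy)-2,6-dimethoxyphenoxy]-3,5-dimethoxybenzene | COc1cc(OC)cc(Oc2c(OC)cc(Oc3c(OC)cc(OC)c(Br)c3OC)cc2OC)c1
F3 | step 7 | 3-oxocyclobut-1-en-1-yl 4-methylbenzenesulfonate | Cc1ccc(cc1)S(=O)(=O)OC1=CC(=O)C1
F4 | step 3 | 4-fluoro-2,6-dimethoxybenzaldehyde | COc1cc(F)cc(OC)c1C=O
F5 | step 9 | 4-bromo-2-[4-(3,5-diacetoxyphenoxy)-3,5-diacetoxyphenoxy]benzene-1,3,5-triyl triacetate | CC(=O)Oc1cc(OC(C)=O)cc(Oc2c(OC(C)=O)cc(Oc3c(OC(C)=O)cc(OC(C)=O)c(Br)c3OC(C)=O)cc2OC(C)=O)c1
A1 | alternative 1 | 2-[4-(3,5-dimethoxyphenoxy)-3,5-dimethoxyphenoxy]benzene-1,3,5-tricarbaldehyde | O=Cc1cc(C=O)c(Oc2cc(OC)c(Oc3cc(OC)cc(OC)c3)c(OC)c2)c(C=O)c1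
A2 | alternative 1 | 2-[4-(3,5-dimethoxyphenoxy)-3,5-dimethoxyphenoxy]benzene-1,3,5-triol | Oc1cc(O)c(Oc2cc(OC)c(Oc3cc(OC)cc(OC)c3)c(OC)c2)c(O)c1
A3 | alternative 2 | 4-(3-bromo-2,4,6-trimethoxyphenoxy)-2,6-dimethoxybenzaldehyde | COc1cc(Oc2c(OC)cc(OC)c(Br)c2OC)cc(OC)c1C=O
A4 | alternative 3 | dimethyl 2-[4-(3,5-dimethoxyphenoxy)-3,5-dimethoxyphenoxy]propanedioate | COC(=O)C(Oc1cc(OC)c(Oc2cc(OC)cc(OC)c2)c(OC)c1)C(=O)OC
A5 | alternative 3 | dimethyl 3-oxopentanedioate | COC(=O)CC(=O)CC(=O)OC
A6 | alternative 3 | dimethyl 5-[4-(3,5-dimethoxyphenoxy)-3,5-dimethoxyphenoxy]-2,4,6-trihydroxyisophthalate | COC(=O)c1c(O)c(C(=O)OC)c(O)c(Oc2cc(OC)c(Oc3cc(OC)cc(OC)c3)c(OC)c2)c1O
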